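**Remarks on the chemistry (assumptions and design decisions)**

- Ring A is numbered O1, C2 (CH3), C3 (CHO or its precursor), C4 (acetate arm), C5 (carboxyl carbon), C6. This numbering is also used for the lactone intermediates.
- Structure check: the target is (2S,3R,4R), with the substituents at C2, C3 and C4 on alternating faces (2,3-trans, 3,4-trans). Lactone 9 and adduct 14 carry the same spatial arrangement. The C3 descriptor changes from S to R in step 12 only because CH2O becomes CHO. No structure needed correction.
- One point of stereochemical reasoning is tightened. On the diequatorial half-chair of 9, chair-like axial attack at C4 would come syn to the C3 arm. The anti adduct must therefore arise from the diaxial half-chair or from the anti, twist-boat-like approach (see step 6).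
- The C3 hydroxymethyl group is carried as a tert-butyldiphenylsilyl (TBDPS) ether. A smaller silyl ether would not survive the acidic methanol of step 7, and the larger group shields the syn face of C4 better.
- The catechol is carried as two benzyl ethers so that the last step is a neutral hydrogenolysis.
- Assumption: compounds 1, 4, 7, 10, 11 and 18 and all reagents and catalysts are purchased.

## Structural features

The target is a 3,4-dihydro-2H-pyran (ring A) in which O1–C6=C5–CO2Me forms a vinylogous carbonate. C2 carries a methyl group, C3 a formyl group and C4 a CH2CO2 arm esterified with 2-(3,4-dihydroxyphenyl)ethanol (ring B, a catechol), so rings A and B are joined only through a flexible ester chain. C2 (S), C3 (R) and C4 (R) are contiguous and all-trans. C3 is α to the aldehyde and can equilibrate, but trans to both neighbours is the favoured arrangement; C2 and C4 are fixed once made. Several groups are fragile: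

- the aldehyde makes C3–H acidic, and base can open ring A by β-elimination of O1 and so scramble C2;
- the enol ether can be hydrated by aqueous acid;
- the catechol is oxidised easily, so no oxidant may be used after its release;
- a free C3 hydroxymethyl group can attack the side-chain ester or C6.

The real difficulty is the C4 stereocentre, which lies between the C3 centre and the sp2 carbon C5, together with the order of events at the end. The key step uses the fact that C4 and C5 are the β- and α-carbons of the carboxyl group on C5. Bonding that carboxyl carbon to O1 turns ring A into an α,β-unsaturated δ-lactone in which C4 is a Michael acceptor next to the C3 stereocentre, and C5 becomes an enolate carbon that can accept C6 as a formyl group. The resulting α-formyl lactone is a masked form of the vinylogous carbonate.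

## Logic of the disconnections

**23 ⇒ 22.** The two aryl O–CH2Ph bonds of ring B are added retrosynthetically. The catechol must stay masked through esterification, fluoride treatment and oxidation. Hydrogenolysis releases it without base (which would open ring A at C2–O1) and without aqueous acid (which would hydrate C5=C6). The last step then touches no stereocentre. The forward step must spare the formyl group and the C5=C6 bond.

**22 ⇒ 21 ⇒ 20.** The C3 formyl group is traced back to C3–CH2OH and then to its silyl ether (O–Si bond). The aldehyde labilises C3–H and the C2–O1 bond, so it is unveiled as late as possible. This demands a non-basic desilylation and a near-neutral oxidation, and a free alcohol in 21 that does not attack the side-chain ester.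

**20 ⇒ 17 + 19, 19 ⇒ 18, 17 ⇒ 16.** The acyl C–O bond of the side-chain ester is cut, which separates ring B in a convergent way. 19 comes from 18 by cutting the two benzyl O–C bonds. The acid 17 must be distinguishable from the methyl ester on C5, so it is traced to the tert-butyl ester 16 (alkyl–O cleavage). The forward steps need a chemoselective ester cleavage and a mild coupling.

**16 ⇒ 14 (through 15).** The O1–C6 bond is cut and O1 is reconnected to the carboxyl carbon on C5; the methyl ester O–C bond is cut as well. This turns the vinylogous carbonate into an α-formyl δ-lactone and exposes a 1,3-dicarbonyl retron at C5. The forward step must open the lactone with the solvent alcohol and reclose O1 on C6 without losing the silyl ether or the tert-butyl ester.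

**14 ⇒ 9 + 10 + 11 (through 12 and 13).** The C5–C6 bond (Claisen retron) and the C4–CH2 bond (Michael retron) are cut. Two skeletal bonds and the C4 stereocentre disappear, leaving an unsaturated lactone with only the C2 and C3 centres. The forward step needs 1,4-addition, attack at C4 anti to the C3 arm, and C-formylation at C5 only.

**9 ⇒ 8 ⇒ 6 + 7.** The C4=C5 bond is cut by a metathesis retron and then the ester O–C(=O) bond. This gives an acyclic homoallylic alcohol and a three-carbon acyl unit. The forward ring closure must tolerate the allylic branch.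

**6 ⇒ 3 + 4 (through 5).** The C2–C3 bond is cut; it carries both remaining stereocentres. The anti homoallylic alcohol is an allylboration retron, so both centres come from achiral fragments in one catalytic step. This demands E geometry in 3 and a chiral catalyst that selects the face of 4.

**3 ⇒ 2 ⇒ 1.** The C–B bond and the O–Si bond are cut, leading to a symmetric diol. The forward steps need monofunctionalisation and an allylic substitution that gives the linear E isomer.

## Other disconnections considered

**Alternative 1:** The cut is O1–C2 and C3–C4. It divides ring A into the enal A3 ((E)-but-2-enal; supplies CH3, C2, C3 and the formyl carbon) and the 2-formylglutaconate diester A2 (supplies O1, C6, C5, C4 and both ester arms, with the catechol as acetonide). In the forward step a diarylprolinol silyl ether converts A3 into its iminium ion. The enol oxygen of A2 adds to C2 (oxa-Michael), the enamine carbon C3 then adds to C4 of the enoate (6-exo-trig Michael), and hydrolysis gives A1.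
- In its favour: the ring and all three stereocentres would form in one catalytic step, every carbon is at its final oxidation level, and the side-chain ester is already in place. On step economy and redox economy this is clearly the better plan.
- Against it here:
  - The enol of A2 is ambident, and attack through C5 (giving a quaternary centre) competes with attack through oxygen.
  - Oxa-Michael additions to small aliphatic enals are reversible, which threatens the enantiopurity at C2.
  - A2 can lactonise through its enol oxygen onto the distal ester to give a 2-pyranone with loss of the alcohol.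
  - The acceptor is a donor-substituted dienoate of modest electrophilicity.
  - Releasing the catechol from A1 needs aqueous acid in the presence of the aldehyde and the enol ether.
- Comparison: the alternative builds ring A directly in its final form and uses catalyst control at C2, which is equal in principle to the catalyst-controlled allylboration of the chosen plan. The chosen plan sets the stereocentres one after another in steps with close precedent and is therefore more predictable, at the price of about twice as many steps.

**Alternative 2:** The cut is C2–O1 and C6–O1 in the retro-Baeyer–Villiger sense. It leads from the lactone A4 to the all-trans cyclopentanone A5. In the forward step a buffered peracid inserts oxygen between C6 and the more substituted carbon C2 with retention at C2.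
- In its favour: the three stereocentres are assembled on a five-membered ring where the all-trans arrangement is thermodynamically preferred and the α-methyl centre can be equilibrated. The migratory preference and the retention are dependable. On confidence in the relative configuration of C2, C3 and C4 this alternative is the better of the two, because the chosen Michael addition has opposing directing groups.
- Against it here: in A4, C6 is at the carboxyl level and C5 is a bare methylene. C6 must then be reduced to the enol-ether level and C5 carboxylated (lactol, dehydration, acylation of the enol ether, haloform-type methanolysis), which costs about four extra steps. The acetal and the tert-butyl ester must survive peracid and hydride, and A5 itself needs a multi-step asymmetric synthesis.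
- Comparison: in the chosen plan the C5 carboxyl carbon is already present as the lactone carbonyl and C6 arrives at the right oxidation level by formylation, so the sequence after the key step is shorter. Mechanistically the ring expansion is more certain than the chosen key step; on step economy the chosen plan is better.

**Alternative 3:** The cut is C4–C5 and the C3–formyl bond. It leads from A6 to the β,γ-unsaturated lactone A7, in which the acetate arm is tied to the C2 oxygen, and methyl diformylacetate A8. In the forward step photoexcited A8 adds as its enol across C3=C4 of A7, and the cyclobutanol opens by retro-aldol cleavage.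
- In its favour: the suprafacial [2+2] addition fixes the C3/C4 relation by mechanism (cis on the temporary lactone equals trans in ring A). Approach anti to the methyl group would set both relative to C2. The formyl group and the formylacetate unit arrive together at the right oxidation levels. The later ring switch is the same kind of lactone-to-vinylogous-carbonate isomerisation as in the chosen plan, so the two plans are equal on that point, and the step count would be lower, which is better.
- Against it here: the two alkene carbons of A7 are sterically and electronically similar, so the orientation of the photoaddition is not secured. A7 isomerises easily into conjugation. From A6 onward the C3 aldehyde is free through methanolysis, esterification and deprotection, which exposes it to epimerisation and β-elimination.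
- Comparison: the chosen plan is longer but keeps C3 at the alcohol level until the penultimate step and forms each bond with defined regiochemistry. The alternative is shorter and more convergent but weaker on regiocontrol and on functional-group exposure.

Key step: step 6

## Route

Step 1
Reactants: 1 (E)-but-2-ene-1,4-diol
Product: 2 (E)-4-[(tert-butyldiphenylsilyl)oxy]but-2-en-1-ol
Conditions: TBDPSCl (1.0 equiv), imidazole (1.2 equiv), 1 (3 equiv), DMF, 0 °C to rt
Reagents that add atoms: tert-butyl(chloro)diphenylsilane, CC(C)(C)[Si](Cl)(c1ccccc1)c1ccccc1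
Why: Monosilylation of a symmetric diol used in excess; the unreacted diol is removed by aqueous extraction and the E geometry is untouched.

Step 2
Reactants: 2 (E)-4-[(tert-butyldiphenylsilyl)oxy]but-2-en-1-ol
Product: 3 2-[(E)-4-[(tert-butyldiphenylsilyl)oxy]but-2-en-1-yl]-4,4,5,5-tetramethyl-1,3,2-dioxaborolane
Conditions: B2pin2 (1.2 equiv), Pd(MeCN)4(BF4)2 (5 mol%), DMSO/MeOH, rt to 40 °C
Reagents that add atoms: bis(pinacolato)diboron, CC1(C)OB(OC1(C)C)B1OC(C)(C)C(C)(C)O1
Why: Palladium-catalysed borylation of an allylic alcohol with a cationic divalent palladium catalyst: the diboron activates the hydroxyl as a leaving group and the η3-allyl intermediate is borylated at its less hindered terminus, which should give the linear E allylboronate; the silyl ether is a poor leaving group and stays.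

Step 3
Reactants: 3 2-[(E)-4-[(tert-butyldiphenylsilyl)oxy]but-2-en-1-yl]-4,4,5,5-tetramethyl-1,3,2-dioxaborolane; 4 acetaldehyde
Product: 6 (2S,3S)-3-[[(tert-butyldiphenylsilyl)oxy]methyl]pent-4-en-2-ol, via pinacol borate ester 5 (not isolated)
Conditions: (R)-3,3'-bis(2,4,6-triisopropylphenyl)-1,1'-binaphthyl-2,2'-diyl hydrogen phosphate (5 mol%), 4 (3 equiv, cold toluene solution), 4 Å MS, toluene, −30 °C, sealed; aq. NaHCO3
Reagents that add atoms: none
Why: Chiral phosphoric acid-catalysed allylboration through a closed chair (Zimmerman–Traxler type) transition state: the E geometry of 3 places CH2OSi equatorial and gives the anti relation of C2–OH and the C3 arm, while the phosphate, hydrogen-bonded to a boronate oxygen, selects the aldehyde face. The (R) acid is expected by analogy with crotyl transfer to give (2S,3S); the sense is to be confirmed by Mosher ester analysis and the antipodal acid used if needed.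

Step 4
Reactants: 6 (2S,3S)-3-[[(tert-butyldiphenylsilyl)oxy]methyl]pent-4-en-2-ol; 7 prop-2-enoyl chloride (acryloyl chloride)
Product: 8 (2S,3S)-3-[[(tert-butyldiphenylsilyl)oxy]methyl]pent-4-en-2-yl prop-2-enoate
Conditions: Et3N (1.5 equiv), DMAP (5 mol%), CH2Cl2, −20 to 0 °C
Reagents that add atoms: none
Why: O-Acylation of a secondary alcohol under nucleophilic catalysis; neither stereocentre is involved.

Step 5
Reactants: 8 (2S,3S)-3-[[(tert-butyldiphenylsilyl)oxy]methyl]pent-4-en-2-yl prop-2-enoate
Product: 9 (5S,6S)-5-[[(tert-butyldiphenylsilyl)oxy]methyl]-6-methyl-5,6-dihydro-2H-pyran-2-one (trans)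
Conditions: second-generation Grubbs catalyst RuCl2(=CHPh)(H2IMes)(PCy3) (5 mol%), CH2Cl2 (0.01 M), 40 °C
Reagents that add atoms: none
Why: Ring-closing metathesis: the catalyst loads on the terminal alkene and closes onto the acrylate with loss of ethene, a standard entry to 5,6-dihydro-2H-pyran-2-ones; the stereocentres are not touched.

Step 6
Reactants: 9 (5S,6S)-5-[[(tert-butyldiphenylsilyl)oxy]methyl]-6-methyl-5,6-dihydro-2H-pyran-2-one; 10 tert-butyl acetate; 11 ethyl formate
Product: 14 tert-butyl 2-[(3Z,4R,5S,6S)-5-[[(tert-butyldiphenylsilyl)oxy]methyl]-3-(hydroxymethylidene)-6-methyl-2-oxooxan-4-yl]acetate, via lithium enolate of tert-butyl acetate 12 (not isolated), via lithium lactone enolate 13 (not isolated)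
Conditions: LiN(iPr)2 (1.2 equiv), 10 (1.3 equiv), THF, −78 °C; 9, −78 °C; 11 (3 equiv), −78 to −20 °C; aq. NH4Cl
Reagents that add atoms: none
Why: LiN(iPr)2 converts 10 into 12, which adds in a Michael fashion to C4 of 9 and generates the lactone enolate 13 at C5; 13 is then C-acylated by 11 in a crossed Claisen condensation, and the expelled ethoxide deprotonates the formyl lactone, which drives the acylation and stops it at monoformylation, so that the quench should give 14 as its hydrogen-bonded Z enol. The closest known reaction type is the tandem conjugate addition and enolate trapping of lithium ester enolates on 5,6-dihydro-2H-pyran-2-ones and butenolides. Two skeletal bonds form (C4–CH2 and C5–C6) and no ring closes. The only new stereocentre, C4, is controlled by the adjacent C3 centre: the trans-disubstituted half-chair of 9 can place the C3 arm and the C2 methyl group pseudoaxial at little cost, because the ring atoms 1,3 to them carry no axial substituent, and attack at C4 antiperiplanar to the pseudoaxial C3–CH2OSi bond is then the stereoelectronically favoured axial trajectory. On the diequatorial half-chair the chair-like axial attack would come syn and gauche to CH2OSi, which the bulk of the TBDPS group is meant to block, so the diaxial pathway or the anti approach should dominate, and both give the 3,4-trans adduct. The step needs 1,4- over 1,2-addition (hindered, stabilised tert-butyl ester enolate at −78 °C and an unhindered β-carbon), anti over syn attack (large silyl ether next to C4), and formylation at C5 and not at the tert-butyl ester α-carbon (the enolate is generated at C5 and trapped cold before proton transfer, and the α-formyl lactone is the more acidic, thermodynamically favoured product). The C2 methyl group lies 1,3 to the incoming nucleophile on the anti face and opposes the C3 arm, so the diastereomer ratio is to be checked on 14 or after step 7.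

Step 7
Reactants: 14 tert-butyl 2-[(3Z,4R,5S,6S)-5-[[(tert-butyldiphenylsilyl)oxy]methyl]-3-(hydroxymethylidene)-6-methyl-2-oxooxan-4-yl]acetate
Product: 16 methyl (2S,3S,4R)-4-(2-tert-butoxy-2-oxoethyl)-3-[[(tert-butyldiphenylsilyl)oxy]methyl]-2-methyl-3,4-dihydro-2H-pyran-5-carboxylate, via cyclic methyl acetal 15 (not isolated)
Conditions: CSA (0.2 equiv), MeOH, 40 °C; pyridine (0.3 equiv), evaporate; toluene, 110 °C, 4 Å MS
Reagents that add atoms: methanol, CO
Why: Acyl-lactone rearrangement: acid-catalysed methanolysis turns the lactone carbonyl into the C5 methyl ester and frees the C2 hydroxyl, which is captured by the formyl carbon C6 as the cyclic methyl acetal 15. The pyridinium sulfonate formed in the flask then catalyses loss of methanol, as in the acid-catalysed transetherification of β-alkoxyacrylates, to give the conjugated enol ether. The C2–O bond is never broken and C3 and C4 are not enolisable, so the three stereocentres are retained.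

Step 8
Reactants: 16 methyl (2S,3S,4R)-4-(2-tert-butoxy-2-oxoethyl)-3-[[(tert-butyldiphenylsilyl)oxy]methyl]-2-methyl-3,4-dihydro-2H-pyran-5-carboxylate
Product: 17 2-[(2S,3S,4R)-3-[[(tert-butyldiphenylsilyl)oxy]methyl]-5-(methoxycarbonyl)-2-methyl-3,4-dihydro-2H-pyran-4-yl]acetic acid
Conditions: TFA/CH2Cl2 (1:4), 0 °C to rt; toluene azeotrope
Reagents that add atoms: none
Why: Acid-induced alkyl–oxygen cleavage of the tert-butyl ester with loss of 2-methylpropene; the methyl ester, the acceptor-substituted enol ether and the primary TBDPS ether should tolerate anhydrous TFA for the short time needed.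

Step 9
Reactants: 18 2-(3,4-dihydroxyphenyl)ethanol (hydroxytyrosol)
Product: 19 2-[3,4-bis(benzyloxy)phenyl]ethan-1-ol
Conditions: BnBr (2.2 equiv), K2CO3 (2.5 equiv), acetone, 55 °C, argon
Reagents that add atoms: benzyl bromide, BrCc1ccccc1
Why: Williamson etherification: carbonate deprotonates only the phenols, so the aliphatic hydroxyl stays free for step 10.

Step 10
Reactants: 17 2-[(2S,3S,4R)-3-[[(tert-butyldiphenylsilyl)oxy]methyl]-5-(methoxycarbonyl)-2-methyl-3,4-dihydro-2H-pyran-4-yl]acetic acid; 19 2-[3,4-bis(benzyloxy)phenyl]ethan-1-ol
Product: 20 methyl (2S,3S,4R)-4-[2-[2-[3,4-bis(benzyloxy)phenyl]ethoxy]-2-oxoethyl]-3-[[(tert-butyldiphenylsilyl)oxy]methyl]-2-methyl-3,4-dihydro-2H-pyran-5-carboxylate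
Conditions: EDC·HCl (1.3 equiv), DMAP (0.1 equiv), CH2Cl2, 0 °C to rt
Reagents that add atoms: none
Why: Steglich esterification of a primary alcohol; no aldehyde is present yet, so the mild base cannot cause β-elimination in ring A.

Step 11
Reactants: 20 methyl (2S,3S,4R)-4-[2-[2-[3,4-bis(benzyloxy)phenyl]ethoxy]-2-oxoethyl]-3-[[(tert-butyldiphenylsilyl)oxy]methyl]-2-methyl-3,4-dihydro-2H-pyran-5-carboxylate
Product: 21 methyl (2S,3S,4R)-4-[2-[2-[3,4-bis(benzyloxy)phenyl]ethoxy]-2-oxoethyl]-3-(hydroxymethyl)-2-methyl-3,4-dihydro-2H-pyran-5-carboxylate
Conditions: HF·pyridine (excess), pyridine, THF, 0 °C to rt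
Reagents that add atoms: none
Why: Fluoride-induced Si–O cleavage in a weakly acidic buffered medium; no alkoxide is formed that could transfer the side-chain acyl group to the new primary alcohol, and the benzyl ethers and both esters are inert.

Step 12
Reactants: 21 methyl (2S,3S,4R)-4-[2-[2-[3,4-bis(benzyloxy)phenyl]ethoxy]-2-oxoethyl]-3-(hydroxymethyl)-2-methyl-3,4-dihydro-2H-pyran-5-carboxylate
Product: 22 methyl (2S,3R,4R)-4-[2-[2-[3,4-bis(benzyloxy)phenyl]ethoxy]-2-oxoethyl]-3-formyl-2-methyl-3,4-dihydro-2H-pyran-5-carboxylate
Conditions: Dess–Martin periodinane (1.3 equiv), pyridine (3 equiv), CH2Cl2, 0 °C to rt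
Reagents that add atoms: none
Why: Dess–Martin oxidation stops at the aldehyde under near-neutral conditions; C3 keeps its configuration, which is also the thermodynamically preferred one (trans to both neighbours).

Step 13
Reactants: 22 methyl (2S,3R,4R)-4-[2-[2-[3,4-bis(benzyloxy)phenyl]ethoxy]-2-oxoethyl]-3-formyl-2-methyl-3,4-dihydro-2H-pyran-5-carboxylate
Product: 23 methyl (2S,3R,4R)-4-[2-[2-(3,4-dihydroxyphenyl)ethoxy]-2-oxoethyl]-3-formyl-2-methyl-3,4-dihydro-2H-pyran-5-carboxylate (target)
Conditions: H2 (1 atm), 10% Pd/C, EtOAc, rt; filtration under argon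
Reagents that add atoms: none
Why: Hydrogenolysis of aryl benzyl ethers is fast on palladium, whereas the aliphatic aldehyde and the trisubstituted donor–acceptor C5=C6 bond should be reduced much more slowly; the neutral medium avoids β-elimination at C3–C2 and hydration of the enol ether.

## Compound list

1 | (E)-but-2-ene-1,4-diol | OC/C=C/CO | starting material
2 | (E)-4-[(tert-butyldiphenylsilyl)oxy]but-2-en-1-ol | OC/C=C/CO[Si](c1ccccc1)(c1ccccc1)C(C)(C)C | intermediate
3 | 2-[(E)-4-[(tert-butyldiphenylsilyl)oxy]but-2-en-1-yl]-4,4,5,5-tetramethyl-1,3,2-dioxaborolane | CC1(C)OB(C/C=C/CO[Si](c2ccccc2)(c2ccccc2)C(C)(C)C)OC1(C)C | intermediate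
4 | acetaldehyde | CC=O | starting material
5 | pinacol borate ester of 6 (O–B bond at the C2 oxygen; not isolated) | C[C@H](OB1OC(C)(C)C(C)(C)O1)[C@H](CO[Si](c1ccccc1)(c1ccccc1)C(C)(C)C)C=C | intermediate
6 | (2S,3S)-3-[[(tert-butyldiphenylsilyl)oxy]methyl]pent-4-en-2-ol | C[C@H](O)[C@H](CO[Si](c1ccccc1)(c1ccccc1)C(C)(C)C)C=C | intermediate
7 | prop-2-enoyl chloride | C=CC(Cl)=O | starting material
8 | (2S,3S)-3-[[(tert-butyldiphenylsilyl)oxy]methyl]pent-4-en-2-yl prop-2-enoate | C[C@H](OC(=O)C=C)[C@H](CO[Si](c1ccccc1)(c1ccccc1)C(C)(C)C)C=C | intermediate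
9 | (5S,6S)-5-[[(tert-butyldiphenylsilyl)oxy]methyl]-6-methyl-5,6-dihydro-2H-pyran-2-one (trans) | C[C@@H]1OC(=O)C=C[C@H]1CO[Si](c1ccccc1)(c1ccccc1)C(C)(C)C | intermediate
10 | tert-butyl acetate | CC(=O)OC(C)(C)C | starting material
11 | ethyl formate | CCOC=O | starting material
12 | lithium enolate of tert-butyl acetate (not isolated) | [Li]OC(=C)OC(C)(C)C | intermediate
13 | lithium enolate of the all-trans Michael adduct lactone (not isolated) | C[C@@H]1OC(O[Li])=C[C@H](CC(=O)OC(C)(C)C)[C@H]1CO[Si](c1ccccc1)(c1ccccc1)C(C)(C)C | intermediate
14 | tert-butyl 2-[(3Z,4R,5S,6S)-5-[[(tert-butyldiphenylsilyl)oxy]methyl]-3-(hydroxymethylidene)-6-methyl-2-oxooxan-4-yl]acetate (all-trans) | C[C@@H]1OC(=O)/C(=C\O)[C@H](CC(=O)OC(C)(C)C)[C@H]1CO[Si](c1ccccc1)(c1ccccc1)C(C)(C)C | intermediate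
15 | methyl 4-(2-tert-butoxy-2-oxoethyl)-5-[[(tert-butyldiphenylsilyl)oxy]methyl]-2-methoxy-6-methyloxane-3-carboxylate (epimers at the acetal and ester carbons; the three centres from 14 unchanged; not isolated) | COC(=O)C1C(OC)O[C@@H](C)[C@H](CO[Si](c2ccccc2)(c2ccccc2)C(C)(C)C)[C@H]1CC(=O)OC(C)(C)C | intermediate
16 | methyl (2S,3S,4R)-4-(2-tert-butoxy-2-oxoethyl)-3-[[(tert-butyldiphenylsilyl)oxy]methyl]-2-methyl-3,4-dihydro-2H-pyran-5-carboxylate | COC(=O)C1=CO[C@@H](C)[C@H](CO[Si](c2ccccc2)(c2ccccc2)C(C)(C)C)[C@H]1CC(=O)OC(C)(C)C | intermediate
17 | 2-[(2S,3S,4R)-3-[[(tert-butyldiphenylsilyl)oxy]methyl]-5-(methoxycarbonyl)-2-methyl-3,4-dihydro-2H-pyran-4-yl]acetic acid | COC(=O)C1=CO[C@@H](C)[C@H](CO[Si](c2ccccc2)(c2ccccc2)C(C)(C)C)[C@H]1CC(=O)O | intermediate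
18 | 2-(3,4-dihydroxyphenyl)ethanol (hydroxytyrosol) | OCCc1ccc(O)c(O)c1 | starting material
19 | 2-[3,4-bis(benzyloxy)phenyl]ethan-1-ol | OCCc1ccc(OCc2ccccc2)c(OCc2ccccc2)c1 | intermediate
20 | methyl (2S,3S,4R)-4-[2-[2-[3,4-bis(benzyloxy)phenyl]ethoxy]-2-oxoethyl]-3-[[(tert-butyldiphenylsilyl)oxy]methyl]-2-methyl-3,4-dihydro-2H-pyran-5-carboxylate | COC(=O)C1=CO[C@@H](C)[C@H](CO[Si](c2ccccc2)(c2ccccc2)C(C)(C)C)[C@H]1CC(=O)OCCc1ccc(OCc2ccccc2)c(OCc2ccccc2)c1 | intermediate
21 | methyl (2S,3S,4R)-4-[2-[2-[3,4-bis(benzyloxy)phenyl]ethoxy]-2-oxoethyl]-3-(hydroxymethyl)-2-methyl-3,4-dihydro-2H-pyran-5-carboxylate | COC(=O)C1=CO[C@@H](C)[C@H](CO)[C@H]1CC(=O)OCCc1ccc(OCc2ccccc2)c(OCc2ccccc2)c1 | intermediate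
22 | methyl (2S,3R,4R)-4-[2-[2-[3,4-bis(benzyloxy)phenyl]ethoxy]-2-oxoethyl]-3-formyl-2-methyl-3,4-dihydro-2H-pyran-5-carboxylate | COC(=O)C1=CO[C@@H](C)[C@H](C=O)[C@H]1CC(=O)OCCc1ccc(OCc2ccccc2)c(OCc2ccccc2)c1 | intermediate
23 | methyl (2S,3R,4R)-4-[2-[2-(3,4-dihydroxyphenyl)ethoxy]-2-oxoethyl]-3-formyl-2-methyl-3,4-dihydro-2H-pyran-5-carboxylate | COC(=O)C1=CO[C@@H](C)[C@H](C=O)[C@H]1CC(=O)OCCc1ccc(O)c(O)c1 | target

## Step count and least certain steps

Total: 13 steps. Longest linear sequence: 12 steps (1 to 23 through steps 1–8 and 10–13); 19 is made from 18 in one step.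

**Step 6 (key step).** The most likely failure is poor facial selectivity at C4, because the C3 arm and the C2 methyl group of the trans lactone direct the nucleophile to opposite faces. Secondary risks are γ-deprotonation of 9 and proton transfer in 13 before the formate reacts. The fallback separates the two bond formations. It sets out from 9 and 10. Compound 10 is converted with LiN(iPr)2 and TBSCl into the silyl ketene acetal tert-butyl[(1-tert-butoxyethenyl)oxy]dimethylsilane F1. A Mukaiyama–Michael addition of F1 to 9 (TBSOTf 10 mol%, CH2Cl2, −78 °C) runs through an open transition state on the silyl-activated lactone, where the approach past the large C3 arm should be penalised more strongly. After hydrolytic work-up it gives the saturated lactone tert-butyl 2-[(2S,3S,4R)-3-[[(tert-butyldiphenylsilyl)oxy]methyl]-2-methyl-6-oxooxan-4-yl]acetate F2, which can be purified to one diastereomer. Claisen formylation of F2 with 11 (NaH, catalytic EtOH, THF) under thermodynamic control places the formyl group on the more acidic lactone α-carbon and returns to the route at 14.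

**Step 3.** The most likely failure is low enantioselectivity, because the smallest aliphatic aldehyde offers little steric differentiation in the chiral ion pair; loss of the volatile 4 may also lower conversion. The fallback is auxiliary-controlled and bypasses steps 1–3. It sets out from 4. (4R)-4-Benzyl-3-[(E)-but-2-enoyl]-1,3-oxazolidin-2-one F3 is made from (R)-4-benzyl-1,3-oxazolidin-2-one and (E)-but-2-enoyl chloride. It is converted with Bu2BOTf and Et3N into its boron dienolate, which reacts at the α-carbon with 4 in an Evans syn-aldol reaction to give (4R)-4-benzyl-3-[(2R,3S)-2-ethenyl-3-hydroxybutanoyl]-1,3-oxazolidin-2-one F4. Reduction with LiBH4 removes the auxiliary and gives (2S,3S)-2-ethenylbutane-1,3-diol F5. Selective silylation of the primary hydroxyl (TBDPSCl, imidazole) returns to the route at 6.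

**Step 7.** The most likely failures are incomplete loss of methanol from 15, and acid-induced cleavage of the tert-butyl ester or the silyl ether; a free C3 hydroxymethyl group would then add to C6. The fallback runs under base and sets out from 14. O-Methylation (Me2SO4, K2CO3, acetone) gives tert-butyl 2-[(4R,5S,6S)-5-[[(tert-butyldiphenylsilyl)oxy]methyl]-3-(methoxymethylidene)-6-methyl-2-oxooxan-4-yl]acetate F6. NaOMe in MeOH at rt then opens the lactone to the methyl ester, and the C2 alkoxide adds to C6 of the β-methoxyacrylate and expels methoxide. This returns to the route at 16.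

**Step 11.** The most likely failure is acyl transfer from the side-chain ester to the liberated primary alcohol (lactonisation with loss of 19), or addition of that alcohol to C6. The fallback changes the order of events so that the alcohol is released while the arm is still a hindered tert-butyl ester. It sets out from 16. Desilylation (HF·pyridine) gives methyl (2S,3S,4R)-4-(2-tert-butoxy-2-oxoethyl)-3-(hydroxymethyl)-2-methyl-3,4-dihydro-2H-pyran-5-carboxylate F7. Dess–Martin oxidation gives methyl (2S,3R,4R)-4-(2-tert-butoxy-2-oxoethyl)-3-formyl-2-methyl-3,4-dihydro-2H-pyran-5-carboxylate F8. TFA gives 2-[(2S,3R,4R)-3-formyl-5-(methoxycarbonyl)-2-methyl-3,4-dihydro-2H-pyran-4-yl]acetic acid F9. Carbodiimide coupling of F9 with 19 at 0 °C returns to the route at 22.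

**Step 13.** The most likely failures are over-reduction (aldehyde to alcohol, or saturation of C5=C6) competing with a sluggish second debenzylation, and air oxidation of the catechol during isolation. The fallback replaces the hydrogenolysable ethers by allyl ethers and sets out from 17 and 18. Compound 18 with allyl bromide and K2CO3 gives 2-[3,4-bis(prop-2-en-1-yloxy)phenyl]ethan-1-ol F10. Coupling with 17 gives methyl (2S,3S,4R)-4-[2-[2-[3,4-bis(prop-2-en-1-yloxy)phenyl]ethoxy]-2-oxoethyl]-3-[[(tert-butyldiphenylsilyl)oxy]methyl]-2-methyl-3,4-dihydro-2H-pyran-5-carboxylate F11. Desilylation gives methyl (2S,3S,4R)-4-[2-[2-[3,4-bis(prop-2-en-1-yloxy)phenyl]ethoxy]-2-oxoethyl]-3-(hydroxymethyl)-2-methyl-3,4-dihydro-2H-pyran-5-carboxylate F12. Oxidation gives methyl (2S,3R,4R)-4-[2-[2-[3,4-bis(prop-2-en-1-yloxy)phenyl]ethoxy]-2-oxoethyl]-3-formyl-2-methyl-3,4-dihydro-2H-pyran-5-carboxylate F13. Deallylation with Pd(PPh3)4 (zerovalent palladium) and sodium 4-methylbenzenesulfinate in THF/MeOH at rt returns to the route at 23.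

## Further compounds

F1 | step 6 | tert-butyl[(1-tert-butoxyethenyl)oxy]dimethylsilane | C=C(OC(C)(C)C)O[Si](C)(C)C(C)(C)C
F2 | step 6 | tert-butyl 2-[(2S,3S,4R)-3-[[(tert-butyldiphenylsilyl)oxy]methyl]-2-methyl-6-oxooxan-4-yl]acetate | C[C@@H]1OC(=O)C[C@H](CC(=O)OC(C)(C)C)[C@H]1CO[Si](c1ccccc1)(c1ccccc1)C(C)(C)C
F3 | step 3 | (4R)-4-benzyl-3-[(E)-but-2-enoyl]-1,3-oxazolidin-2-one | C/C=C/C(=O)N1[C@H](Cc2ccccc2)COC1=O
F4 | step 3 | (4R)-4-benzyl-3-[(2R,3S)-2-ethenyl-3-hydroxybutanoyl]-1,3-oxazolidin-2-one | C[C@H](O)[C@H](C(=O)N1[C@H](Cc2ccccc2)COC1=O)C=C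
F5 | step 3 | (2S,3S)-2-ethenylbutane-1,3-diol | C[C@H](O)[C@H](CO)C=C
F6 | step 7 | tert-butyl 2-[(4R,5S,6S)-5-[[(tert-butyldiphenylsilyl)oxy]methyl]-3-(methoxymethylidene)-6-methyl-2-oxooxan-4-yl]acetate | C[C@@H]1OC(=O)C(=COC)[C@H](CC(=O)OC(C)(C)C)[C@H]1CO[Si](c1ccccc1)(c1ccccc1)C(C)(C)C
F7 | step 11 | methyl (2S,3S,4R)-4-(2-tert-butoxy-2-oxoethyl)-3-(hydroxymethyl)-2-methyl-3,4-dihydro-2H-pyran-5-carboxylate | COC(=O)C1=CO[C@@H](C)[C@H](CO)[C@H]1CC(=O)OC(C)(C)C
F8 | step 11 | methyl (2S,3R,4R)-4-(2-tert-butoxy-2-oxoethyl)-3-formyl-2-methyl-3,4-dihydro-2H-pyran-5-carboxylate | COC(=O)C1=CO[C@@H](C)[C@H](C=O)[C@H]1CC(=O)OC(C)(C)C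
F9 | step 11 | 2-[(2S,3R,4R)-3-formyl-5-(methoxycarbonyl)-2-methyl-3,4-dihydro-2H-pyran-4-yl]acetic acid | COC(=O)C1=CO[C@@H](C)[C@H](C=O)[C@H]1CC(=O)O
F10 | step 13 | 2-[3,4-bis(prop-2-en-1-yloxy)phenyl]ethan-1-ol | OCCc1ccc(OCC=C)c(OCC=C)c1
F11 | step 13 | methyl (2S,3S,4R)-4-[2-[2-[3,4-bis(prop-2-en-1-yloxy)phenyl]ethoxy]-2-oxoethyl]-3-[[(tert-butyldiphenylsilyl)oxy]methyl]-2-methyl-3,4-dihydro-2H-pyran-5-carboxylate | COC(=O)C1=CO[C@@H](C)[C@H](CO[Si](c2ccccc2)(c2ccccc2)C(C)(C)C)[C@H]1CC(=O)OCCc1ccc(OCC=C)c(OCC=C)c1
F12 | step 13 | methyl (2S,3S,4R)-4-[2-[2-[3,4-bis(prop-2-en-1-yloxy)phenyl]ethoxy]-2-oxoethyl]-3-(hydroxymethyl)-2-methyl-3,4-dihydro-2H-pyran-5-carboxylate | COC(=O)C1=CO[C@@H](C)[C@H](CO)[C@H]1CC(=O)OCCc1ccc(OCC=C)c(OCC=C)c1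
F13 | step 13 | methyl (2S,3R,4R)-4-[2-[2-[3,4-bis(prop-2-en-1-yloxy)phenyl]ethoxy]-2-oxoethyl]-3-formyl-2-methyl-3,4-dihydro-2H-pyran-5-carboxylate | COC(=O)C1=CO[C@@H](C)[C@H](C=O)[C@H]1CC(=O)OCCc1ccc(OCC=C)c(OCC=C)c1
A1 | alternative 1 | methyl (2S,3R,4R)-4-[2-[2-(2,2-dimethyl-1,3-benzodioxol-5-yl)ethoxy]-2-oxoethyl]-3-formyl-2-methyl-3,4-dihydro-2H-pyran-5-carboxylate | COC(=O)C1=CO[C@@H](C)[C@H](C=O)[C@H]1CC(=O)OCCc1ccc2OC(C)(C)Oc2c1
A2 | alternative 1 | 5-[2-(2,2-dimethyl-1,3-benzodioxol-5-yl)ethyl] 1-methyl (3E)-2-(hydroxymethylidene)pent-3-enedioate | COC(=O)C(=CO)/C=C/C(=O)OCCc1ccc2OC(C)(C)Oc2c1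
A3 | alternative 1 | (E)-but-2-enal | C/C=C/C=O
A4 | alternative 2 | tert-butyl 2-[5-(dimethoxymethyl)-6-methyl-2-oxooxan-4-yl]acetate, all-trans | O=C1C[C@H](CC(=O)OC(C)(C)C)[C@@H](C(OC)OC)[C@H](C)O1
A5 | alternative 2 | tert-butyl 2-[2-(dimethoxymethyl)-3-methyl-4-oxocyclopentyl]acetate, all-trans | O=C1C[C@H](CC(=O)OC(C)(C)C)[C@@H](C(OC)OC)[C@@H]1C
A6 | alternative 3 | methyl 2-(3-formyl-2-methyl-6-oxooxan-4-yl)-3-hydroxyprop-2-enoate, 2,3-trans and 3,4-cis on the lactone | C[C@@H]1OC(=O)C[C@@H](/C(=C/O)C(=O)OC)[C@H]1C=O
A7 | alternative 3 | (6S)-6-methyl-3,6-dihydro-2H-pyran-2-one | C[C@@H]1OC(=O)CC=C1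
A8 | alternative 3 | methyl 2-formyl-3-hydroxyprop-2-enoate (methyl diformylacetate, enol form) | COC(=O)C(C=O)=CO
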